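## Analysis of the target

The target (32) is a cyclohexene. Its ring is numbered here C1 (CH bearing the isopropenyl group), C2=C3 (methyl on C3), C4 (CH bearing the CH2–O–coumarin-7-yl group), C5 (quaternary, carrying a methyl group and a 2-carboxyethyl chain) and C6 (CH2). There are three stereocentres, C1 (S), C4 (R) and C5 (R). The isopropenyl group, the aryloxymethyl group and the acid chain all lie on one ring face, so C4/C5 are contiguous and C1/C4 are 1,4-cis across the ring alkene.

The sensitive points are the doubly allylic C1–H (the skipped diene can slip into conjugation under acid or strong base), the allylic C4 centre (epimerisable whenever its substituent is a carbonyl group), and the coumarin lactone (opened by hydroxide). The difficulty is the quaternary C5 next to C4, together with a remote 1,4 relation on a ring that has no heteroatom or carbonyl to relay stereochemistry.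

The strategy rests on one feature. Because the C1 and C4 substituents are cis, a bond between their first carbons makes C1 and C4 the bridgeheads of a bicyclo[2.2.2]oct-2-ene with bridges C2=C3, C5–C6 and Ca–Cb. Ca is the future central isopropenyl carbon and Cb the future oxymethyl carbon. The C5 chain sits on the same face and can reach an oxygen on Cb as a seven-membered lactone. That bicycle is the Diels–Alder adduct of a 6,6-disubstituted cyclohexa-2,4-dienone (C6 carbonyl, diene C1=C2–C3=C4) with an enol ester. Its O–Cb–Ca–CH2–X array is a Grob fragmentation precursor that returns both side chains at once.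

## Retrosynthetic reasoning

**32 to 29 and 30.** The aryl ether is cut at the CH2–O bond and the acid is masked as its methyl ester (31). This leads back to primary alcohol 29 and the hydroxycoumarin 30. Cutting here keeps the base-sensitive coumarin out of every earlier step. The forward reaction is a Mitsunobu etherification of a β-branched primary alcohol, followed by ester hydrolysis.

**29 to 26.** The C4 hydroxymethyl carbon (Cb) and the central isopropenyl carbon (Ca) are reconnected. In mesylate 26 the Cb–Ca bond, the lactone oxygen on Cb and the sulfonate on the CH2 group of Ca form a Grob array. The forward reaction must open the lactone to the methyl ester, break Cb–Ca to give aldehyde 28, and reduce 28 before C4 can epimerise. What is gained is that the 1,4-cis relation and the cis relation to the chain become consequences of ring geometry (bridgeheads and tether).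

**26 to 21.** Functional-group changes only. The C6 methylene comes from the ketone of 21 through tosylhydrazone 22, and the mesylate from the silyl ether through alcohol 25. The ketone is removed while the bicycle is intact, because after fragmentation it would sit next to the epimerisable C1.

**21 to 20 (key disconnection).** Retro-[4+2] cleavage of C1–Ca and C4–Cb gives dienone 20, in which the enol ester is tied to C5 through the propanoate chain. The tether is what selects the diene face and the orientation of the dienophile, so it has to be in place before the cycloaddition. The forward reaction must outrun bimolecular dimerisation of the dienone.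

**20 to 18.** The dienone is not carried through several steps. It is unveiled last, by dehydrogenating the saturated C1–C2 edge of β,γ-unsaturated ketone 18 through silyl enol ether 19. Direct C-allylation of the corresponding phenol at its methyl-bearing ortho carbon was rejected for four reasons:
- the free ortho position and the oxygen compete for the electrophile;
- an aryl allyl ether is thermodynamically preferred over a monocyclic dienone;
- a 6-allyl dienone can undergo Cope rearrangement;
- the dienone would have to survive chain elaboration and esterification.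

**18 to 10 and 17.** The enol ester C–O bond is cut to give acid 10 and the geometrically defined alkenyl trifluoroborate 17. An oxidative copper-catalysed coupling transfers the E geometry. This avoids the enolate of a β-silyloxy aldehyde, which has no geometric control and can eliminate silyloxide.

**10 to 1 and 2.** The acid comes from the allyl group of 6 (through 7, 8 and 9). The quaternary stereocentre of 6 is cut at the C5–allyl bond, leading to dienol carbonate 5 and enone 4. Enone 4 is the annulation product of 1 and 2. Allylating the extended dienolate at its α-carbon sets the only stereocentre that is carried into the key step, and puts the ring alkene where the dienone will need it.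

**17 to 11.** The trisubstituted E alkene comes from syn carbometalation of alkyne 11 (through 12 and 13), silylation to 14, and iodine–boron exchange (through 15 and 16).

## Alternatives that were turned down

**Alternative 1:** The ring is cut at C3–C4 and C5–C6. The forward key step is an intermolecular Diels–Alder reaction of chiral butenolide A2 (its alkene supplies C4 and C5, its methyl the C5 methyl) with silyloxy diene A3, which adds anti to the menthyloxy group and gives cis-fused lactone acetal A1.
- For: the acetal centre is a dependable face-directing group, both partners are cheap, and the polarity is matched (the nucleophilic CH2 terminus of A3 meets the β-carbon of A2). C4 and the quaternary C5 arrive cis in a known reaction type. On precedent this beats the chosen key step.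
- Against: the β-methyl group makes A2 a deactivated, trisubstituted dienophile that has to form a quaternary carbon intermolecularly. A1 is also far from the target. C1 arrives as a silyl enol ether, so the isopropenyl group and its configuration must be set late with no ring constraint. The alkene must move from C1=C2 to C2=C3, the lactone carbonyl must become the CH2–O carbon, and the one-carbon acetal must be extended by two carbons. The C3 methyl stereocentre is made only to be destroyed.
- Comparison: the chosen route is weaker on precedent for ring formation. In exchange, all three ring stereocentres follow from 21 by geometry, and a single fragmentation delivers the isopropenyl group, the oxymethyl group and the chain together.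

**Alternative 2:** The bonds from the lactone α-carbon (Cα) to C5 and C6 are cut, that is, a cyclopropane fused to C5–C6 and tied to the C4 oxymethyl group as a six-membered lactone. In the forward key step diazoacetate A5, made from a Birch-derived symmetric dienyl carbinol, is cyclopropanated by the chiral catalyst A6. The catalyst selects one of two enantiotopic ring alkenes and gives A4.
- For: access is short, absolute control is catalytic in a known reaction class, and the tether guarantees the C4/C5 relation. The C2=C3 alkene with its methyl group and the CH2–O carbon are already in place. On enantiocontrol precedent and on steps to the key intermediate this is stronger than the chosen route.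
- Against: opening the cyclopropane leaves only a two-carbon acid on C5, so a homologation is needed. The opening must break Cα–C6 and not Cα–C5. C1 of A4 is an unfunctionalised allylic CH2, so the isopropenyl group has to be introduced cis to C4 with nothing to direct it. Allylic C–H insertion and drift of the 1,4-diene into conjugation are competing processes.
- Comparison: the hardest relation in the target (C1 against C4/C5) is left open. The chosen route settles it by construction.

**Alternative 3:** The C5–CH3 and C4–CH2OH bonds are cut. In the forward key step cuprate A9 adds to the β,β-disubstituted enone A8 anti to the C1 isopropenyl group, and the regiodefined enolate is trapped at C4 by formaldehyde A10 to give A7. No ring is closed.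
- For: the step is convergent and uses known chemistry. The stereochemical course is plausible (methyl trans to isopropenyl, hydroxymethyl anti to the new axial methyl). A kinetic enol triflate towards C2 followed by methyl cross-coupling could then install the C2=C3 alkene. On step count and precedent this is stronger than the chosen route.
- Against: conjugate addition that forms a quaternary centre is slow and usually needs silyl activation, which complicates the aldol trapping. Formaldehyde trapping next to a quaternary carbon is capricious. A7 is a β-hydroxy ketone prone to retro-aldol loss and dehydration, and its C4 centre is epimerisable. Each of the three stereocentres depends on a separate facial preference. An enantiopure supply of A8 must also be found.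
- Comparison: the chosen route offers stereocentres locked by bridgeheads and a tether instead of stacked diastereoselectivities, and no epimerisable carbonyl neighbour of C4 until the moment it is reduced.

Key step: step 11

**Remarks and assumptions**
- Atom labels: C1–C6 are the ring carbons of the target as defined above. Ca is the carbon that becomes the central isopropenyl carbon and Cb the carbon that becomes the oxymethyl carbon. Descriptors "a" and "b" refer to Ca and Cb.
- Assumption: the (R)-configured ligand in step 3 is taken to give (S)-6 by analogy with the facial preference of simple 2-alkylcyclohexanone enolates. If the dienolate shows the opposite sense, the enantiomeric ligand is used.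
- Remark: the enol ester is used as the E isomer. The Z isomer would be equally acceptable for C1, C4 and Cb, but it would place the mesyloxymethyl group syn to the Cb alkoxide in step 16 and so allow oxetane closure to compete with fragmentation.

## Route

Step 1
Reactants: 1 propanal; 2 pent-1-en-3-one
Product: 4 2,4-dimethylcyclohex-2-en-1-one (racemic), via 2-methyl-5-oxoheptanal 3 (not isolated)
Conditions: Et2NSiMe3 (cat.), MeCN, reflux; then KOH, aq. THF, reflux
Reagents that add atoms: none
Why: Amine-catalysed Michael addition of the aldehyde (through its enamine) to the vinyl ketone, then base-mediated aldol condensation (Robinson-type annulation); only attack of the ethyl ketone α-carbon on the aldehyde closes a six-membered ring, and the racemic C4 centre is erased in step 2.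

Step 2
Reactants: 4 2,4-dimethylcyclohex-2-en-1-one
Product: 5 allyl 2,4-dimethylcyclohexa-1,3-dien-1-yl carbonate
Conditions: KOt-Bu, THF, 0 °C; then allyl chloroformate, −78 °C
Reagents that add atoms: allyl chloroformate, C=CCOC(=O)Cl
Why: Equilibrating deprotonation should give the extended (γ-deprotonated) potassium dienolate, which the hard chloroformate acylates on oxygen; any product of C-acylation at the α-carbon is the β-keto ester, which enters step 3 through the same palladium dienolate.

Step 3
Reactants: 5 allyl 2,4-dimethylcyclohexa-1,3-dien-1-yl carbonate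
Product: 6 (2S)-2-allyl-2,4-dimethylcyclohex-3-en-1-one
Conditions: Pd2(dba)3 (2.5 mol %), (R)-t-BuPHOX (6 mol %), toluene, 25 °C
Reagents that add atoms: none
Why: Decarboxylative asymmetric Tsuji allylation: ionisation and loss of CO2 give an allylpalladium dienolate that should form the C–C bond at the α-carbon through the usual inner-sphere seven-membered transition state, giving the α-quaternary β,γ-unsaturated ketone. The phosphinooxazoline ligand selects the enolate face and so sets the quaternary stereocentre (C5 of the target).

Step 4
Reactants: 6 (2S)-2-allyl-2,4-dimethylcyclohex-3-en-1-one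
Product: 8 (2S)-2-(3-hydroxypropyl)-2,4-dimethylcyclohex-3-en-1-one, via catechol boronate 7 (not isolated)
Conditions: catecholborane, RhCl(PPh3)3 (2 mol %), THF, 0 °C to rt; then H2O2, aq. NaOH, 0 °C
Reagents that add atoms: hydrogen peroxide, OO
Why: Rhodium-catalysed hydroboration with catecholborane is selective for the monosubstituted alkene over the ketone and the trisubstituted ring alkene and is anti-Markovnikov; oxidation gives the primary alcohol and removes the 1,5-diene that could otherwise undergo Cope rearrangement.

Step 5
Reactants: 8 (2S)-2-(3-hydroxypropyl)-2,4-dimethylcyclohex-3-en-1-one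
Product: 10 3-[(1S)-1,3-dimethyl-6-oxocyclohex-2-en-1-yl]propanoic acid, via aldehyde 9 (not isolated)
Conditions: TEMPO (cat.), PhI(OAc)2, MeCN–H2O, rt
Reagents that add atoms: water, O
Why: Oxoammonium-mediated oxidation of the primary alcohol to the aldehyde and, through its hydrate, to the acid; the ketone and the trisubstituted alkene are not affected under these near-neutral conditions.

Step 6
Reactants: 11 prop-2-yn-1-ol
Product: 13 (E)-3-iodo-2-methylprop-2-en-1-ol, via alkenylalane 12 (not isolated)
Conditions: AlMe3, Cp2ZrCl2 (cat.), CH2Cl2, 0 °C to rt; then I2, THF, −30 °C; aq. K2CO3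
Reagents that add atoms: trimethylaluminium, C[Al](C)C; iodine, II
Why: Negishi carboalumination adds methyl and aluminium syn across the alkyne with aluminium on the terminal carbon; iodinolysis with retention gives the E iodide.

Step 7
Reactants: 13 (E)-3-iodo-2-methylprop-2-en-1-ol
Product: 14 tert-butyl{[(E)-3-iodo-2-methylprop-2-en-1-yl]oxy}dimethylsilane
Conditions: TBSCl, imidazole, CH2Cl2, rt
Reagents that add atoms: tert-butyldimethylsilyl chloride, CC(C)(C)[Si](C)(C)Cl
Why: Standard silylation of a primary allylic alcohol; the silyl ether masks the oxygen that later becomes the fragmentation leaving group.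

Step 8
Reactants: 14 tert-butyl{[(E)-3-iodo-2-methylprop-2-en-1-yl]oxy}dimethylsilane
Product: 17 potassium (E)-{3-[(tert-butyldimethylsilyl)oxy]-2-methylprop-1-en-1-yl}trifluoroborate, via alkenyllithium 15 (not isolated), via lithium alkenyl(triisopropoxy)borate 16 (not isolated)
Conditions: t-BuLi (2 equiv), Et2O, −78 °C; B(Oi-Pr)3, −78 °C to rt; then aq. KHF2, MeOH, 0 °C
Reagents that add atoms: triisopropyl borate, CC(C)OB(OC(C)C)OC(C)C; potassium hydrogen difluoride, [K+].F[H-]F
Why: Iodine–lithium exchange, borylation and fluoride exchange all proceed with retention of alkene geometry and give a bench-stable trifluoroborate; brief cold exposure to KHF2 should spare the alkyl silyl ether.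

Step 9
Reactants: 10 3-[(1S)-1,3-dimethyl-6-oxocyclohex-2-en-1-yl]propanoic acid; 17 potassium (E)-{3-[(tert-butyldimethylsilyl)oxy]-2-methylprop-1-en-1-yl}trifluoroborate
Product: 18 (E)-3-[(tert-butyldimethylsilyl)oxy]-2-methylprop-1-en-1-yl 3-[(1S)-1,3-dimethyl-6-oxocyclohex-2-en-1-yl]propanoate
Conditions: CuBr (10 mol %), DMAP (20 mol %), 4 Å MS, O2 (1 atm), MeCN, 60 °C
Reagents that add atoms: none
Why: Chan–Lam–Evans-type oxidative C–O coupling of a carboxylic acid with an alkenyl trifluoroborate; boron-to-copper transmetalation and C–O reductive elimination retain the E geometry. The conditions are non-enolising, and the ketone partner is stable at this temperature because the dienone does not yet exist.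

Step 10
Reactants: 18 (E)-3-[(tert-butyldimethylsilyl)oxy]-2-methylprop-1-en-1-yl 3-[(1S)-1,3-dimethyl-6-oxocyclohex-2-en-1-yl]propanoate
Product: 20 (E)-3-[(tert-butyldimethylsilyl)oxy]-2-methylprop-1-en-1-yl 3-[(1S)-1,5-dimethyl-2-oxocyclohexa-3,5-dien-1-yl]propanoate, via trimethylsilyl enol ether 19 (not isolated)
Conditions: TMSOTf, Et3N, CH2Cl2, 0 °C; then Pd(OAc)2 (1.1 equiv), MeCN, rt, dark
Reagents that add atoms: none
Why: Saegusa–Ito oxidation: the ketone can enolise only towards its CH2 side, so soft enolisation gives one silyl enol ether; palladation and β-hydride elimination from the allylic CH2 give the linearly conjugated dienone. No strong base is used, so Dieckmann-type attack on the enol ester is avoided; the dienone is kept cold and dark and used at once.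

Step 11
Reactants: 20 (E)-3-[(tert-butyldimethylsilyl)oxy]-2-methylprop-1-en-1-yl 3-[(1S)-1,5-dimethyl-2-oxocyclohexa-3,5-dien-1-yl]propanoate
Product: 21 keto lactone (1S,4S,5S,aS,bR): bicyclo[2.2.2]oct-2-en-6-one core bridged from C5 to Cb by –CH2CH2C(=O)O–; Ca bears CH3 and CH2OTBS
Conditions: toluene (0.005 M), BHT (cat.), 110 °C, dark, Ar
Reagents that add atoms: none
Why: Proposed new method: the conjugated carbonyl lowers the LUMO of the C1=C2–C3=C4 diene of 20 and the trisubstituted enol ester is a moderately electron-rich dienophile, so a concerted, asynchronous inverse-demand [4+2] addition forming C1–Ca and C4–Cb is expected on heating at high dilution. The closest known reaction type is the thermal intramolecular Diels–Alder reaction of 6,6-disubstituted cyclohexa-2,4-dienones with alkenes tethered to the quaternary carbon, which is established for all-carbon and ether tethers closing five- and six-membered rings but not for an ester tether closing a seven-membered ring. The six-membered carbocycle C1–C2–C3–C4–Cb–Ca of the bicyclo[2.2.2]octenone closes by the cycloaddition itself, and the seven-membered lactone (C5, two CH2, C=O, O, Cb, C4) closes as the tether ring when Cb bonds to C4, which requires the ester to take its s-cis conformation in the transition state. C1 and C4 are set as bridgeheads by suprafacial addition to the diene face that carries the C5 chain, the only face the four-atom tether can reach, so the C5 stereocentre from step 3 fixes both and places the Ca–Cb bridge cis to the chain. Cb is fixed by the tether, which holds the acyloxy oxygen on the side of the C5–C6 bridge, and Ca by the E geometry of the dienophile, which puts its methyl group syn to that oxygen and the silyloxymethyl group towards the C2=C3 bridge. Regiochemistry is needed against the modest intrinsic preference of such dienones to bond the oxygen-bearing dienophile carbon to C1; the short tether makes the alternative, an eight-membered lactone spanning C6, much less accessible. Chemoselectivity over bimolecular dienone dimerisation is secured by dilution, and the absence of an allyl group on C5 removes the Cope pathway.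

Step 12
Reactants: 21 keto lactone (1S,4S,5S,aS,bR)
Product: 22 tosylhydrazone of 21 at C6 (1S,4S,5S,aS,bR; C=N geometry not defined)
Conditions: TsNHNH2, PPTS (cat.), MgSO4, THF, 65 °C
Reagents that add atoms: 4-methylbenzenesulfonohydrazide, Cc1ccc(cc1)S(=O)(=O)NN
Why: Acid-catalysed condensation at the only ketone; an aprotic solvent avoids alcoholysis of the lactone, and the product is expected to be crystalline, which would allow the enantiomeric purity set in step 3 to be upgraded by recrystallisation.

Step 13
Reactants: 22 tosylhydrazone of 21
Product: 24 lactone silyl ether with C6 as CH2 (1S,4R,5R,aS,bR), via N-alkyl-N'-tosylhydrazine 23 (not isolated)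
Conditions: catecholborane, CHCl3, 0 °C to rt; then NaOAc·3H2O, reflux
Reagents that add atoms: none
Why: Caglioti-type reduction: hydride adds to the C=N bond, and loss of sulfinate and nitrogen from the resulting hydrazine leaves the methylene group. The alkene is β,γ to C6, so no allylic transposition is expected, and catecholborane leaves the lactone and the silyl ether untouched.

Step 14
Reactants: 24 lactone silyl ether (1S,4R,5R,aS,bR)
Product: 25 lactone alcohol: Ca bears CH3 and CH2OH (1S,4R,5R,aS,bR)
Conditions: HF·pyridine, THF–pyridine, 0 °C to rt
Reagents that add atoms: none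
Why: Fluoride cleavage of the primary silyl ether under non-basic conditions; the hydroxymethyl group is anti to the lactone oxygen across Ca–Cb, so acyl migration is not possible.

Step 15
Reactants: 25 lactone alcohol (1S,4R,5R,aS,bR)
Product: 26 lactone mesylate: Ca bears CH3 and CH2OMs (1S,4R,5R,aS,bR)
Conditions: MsCl, Et3N, CH2Cl2, 0 °C
Reagents that add atoms: methanesulfonyl chloride, CS(=O)(=O)Cl
Why: Sulfonylation of a primary alcohol; the neopentyl position makes the mesylate inert to substitution and it has no β-hydrogen for elimination, so it waits for the fragmentation.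

Step 16
Reactants: 26 lactone mesylate (1S,4R,5R,aS,bR)
Product: 29 methyl 3-[(1R,2R,5S)-2-(hydroxymethyl)-1,3-dimethyl-5-(prop-1-en-2-yl)cyclohex-3-en-1-yl]propanoate, via hydroxy mesylate methyl ester 27 (not isolated), via aldehyde 28 (not isolated)
Conditions: NaOMe, NaBH4, MeOH–THF, 0 °C to rt
Reagents that add atoms: sodium methoxide, C[O-].[Na+]
Why: Methoxide opens the seven-membered lactone to the methyl ester and frees the Cb alkoxide, which triggers a Grob fragmentation: Cb–Ca breaks antiperiplanar to the freely rotating CH2–OMs bond, releasing the C4 formyl group and the C1 isopropenyl group in one event with relief of bicyclic strain. NaBH4, stable in basic methanol, should reduce the epimerisable β,γ-unsaturated aldehyde as it forms. No bond to C1, C4 or C5 is broken, so their configurations carry over, and the anti placement of CH2OMs and the Cb oxygen excludes oxetane closure.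

Step 17
Reactants: 29 methyl 3-[(1R,2R,5S)-2-(hydroxymethyl)-1,3-dimethyl-5-(prop-1-en-2-yl)cyclohex-3-en-1-yl]propanoate; 30 umbelliferone (7-hydroxy-2H-chromen-2-one)
Product: 31 methyl 3-[(1R,2R,5S)-1,3-dimethyl-2-{[(2-oxo-2H-chromen-7-yl)oxy]methyl}-5-(prop-1-en-2-yl)cyclohex-3-en-1-yl]propanoate
Conditions: PPh3, DIAD, THF, 0 °C to rt
Reagents that add atoms: none
Why: Mitsunobu etherification: the acidic phenol is a good pronucleophile and displacement occurs at the primary carbon, so no stereocentre is touched; the ester keeps the carboxyl group out of the reaction.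

Step 18
Reactants: 31 methyl 3-[(1R,2R,5S)-1,3-dimethyl-2-{[(2-oxo-2H-chromen-7-yl)oxy]methyl}-5-(prop-1-en-2-yl)cyclohex-3-en-1-yl]propanoate
Product: 32 3-[(1R,2R,5S)-1,3-dimethyl-2-{[(2-oxo-2H-chromen-7-yl)oxy]methyl}-5-(prop-1-en-2-yl)cyclohex-3-en-1-yl]propanoic acid (target)
Conditions: LiOH, THF–H2O, 0 °C to rt; then aq. HCl to pH 3
Reagents that add atoms: lithium hydroxide, [Li+].[OH-]
Why: Saponification of the unhindered methyl ester; any coumarin lactone opened by hydroxide gives the cis-hydroxycinnamate, which should reclose on acidification, and none of the stereocentres is enolisable.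

## Compound list

1 | propanal | CCC=O | starting material
2 | pent-1-en-3-one (ethyl vinyl ketone) | C=CC(=O)CC | starting material
3 | 2-methyl-5-oxoheptanal (racemic) | CCC(=O)CCC(C)C=O | intermediate
4 | 2,4-dimethylcyclohex-2-en-1-one (racemic) | CC1C=C(C)C(=O)CC1 | intermediate
5 | allyl 2,4-dimethylcyclohexa-1,3-dien-1-yl carbonate | C=CCOC(=O)OC1=C(C)C=C(C)CC1 | intermediate
6 | (2S)-2-allyl-2,4-dimethylcyclohex-3-en-1-one | O=C1CCC(C)=C[C@]1(C)CC=C | intermediate
7 | 2-{3-[(1S)-1,3-dimethyl-6-oxocyclohex-2-en-1-yl]propyl}-1,3,2-benzodioxaborole | O=C1CCC(C)=C[C@]1(C)CCCB1Oc2ccccc2O1 | intermediate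
8 | (2S)-2-(3-hydroxypropyl)-2,4-dimethylcyclohex-3-en-1-one | O=C1CCC(C)=C[C@]1(C)CCCO | intermediate
9 | 3-[(1S)-1,3-dimethyl-6-oxocyclohex-2-en-1-yl]propanal | O=C1CCC(C)=C[C@]1(C)CCC=O | intermediate
10 | 3-[(1S)-1,3-dimethyl-6-oxocyclohex-2-en-1-yl]propanoic acid | O=C1CCC(C)=C[C@]1(C)CCC(=O)O | intermediate
11 | prop-2-yn-1-ol | C#CCO | starting material
12 | (E)-alkenylalane Me2Al–CH=C(CH3)–CH2–O–AlMe2 | C[Al](C)/C=C(C)/CO[Al](C)C | intermediate
13 | (E)-3-iodo-2-methylprop-2-en-1-ol | OC/C(C)=C/I | intermediate
14 | tert-butyl{[(E)-3-iodo-2-methylprop-2-en-1-yl]oxy}dimethylsilane | CC(C)(C)[Si](C)(C)OC/C(C)=C/I | intermediate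
15 | (E)-{3-[(tert-butyldimethylsilyl)oxy]-2-methylprop-1-en-1-yl}lithium | [Li]/C=C(C)/CO[Si](C)(C)C(C)(C)C | intermediate
16 | lithium (E)-{3-[(tert-butyldimethylsilyl)oxy]-2-methylprop-1-en-1-yl}tri(propan-2-yloxy)borate | [Li+].CC(C)O[B-](OC(C)C)(OC(C)C)/C=C(C)/CO[Si](C)(C)C(C)(C)C | intermediate
17 | potassium (E)-{3-[(tert-butyldimethylsilyl)oxy]-2-methylprop-1-en-1-yl}trifluoroborate | [K+].F[B-](F)(F)/C=C(C)/CO[Si](C)(C)C(C)(C)C | intermediate
18 | (E)-3-[(tert-butyldimethylsilyl)oxy]-2-methylprop-1-en-1-yl 3-[(1S)-1,3-dimethyl-6-oxocyclohex-2-en-1-yl]propanoate | O=C1CCC(C)=C[C@]1(C)CCC(=O)O/C=C(\C)CO[Si](C)(C)C(C)(C)C | intermediate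
19 | (E)-3-[(tert-butyldimethylsilyl)oxy]-2-methylprop-1-en-1-yl 3-[(1S)-1,3-dimethyl-6-(trimethylsilyloxy)cyclohexa-2,5-dien-1-yl]propanoate | C[Si](C)(C)OC1=CCC(C)=C[C@]1(C)CCC(=O)O/C=C(\C)CO[Si](C)(C)C(C)(C)C | intermediate
20 | (E)-3-[(tert-butyldimethylsilyl)oxy]-2-methylprop-1-en-1-yl 3-[(1S)-1,5-dimethyl-2-oxocyclohexa-3,5-dien-1-yl]propanoate | O=C1C=CC(C)=C[C@]1(C)CCC(=O)O/C=C(\C)CO[Si](C)(C)C(C)(C)C | intermediate
21 | keto lactone (1S,4S,5S,aS,bR): bicyclo[2.2.2]oct-2-ene with bridgeheads C1 and C4, bridges C2=C3 (methyl on C3), C5–C6 (C5 methyl, C6 ketone) and Ca–Cb (Ca: CH3 and CH2OTBS); seven-membered lactone C5–CH2–CH2–C(=O)–O–Cb | O=C1[C@H]2C=C(C)[C@H]3[C@]1(C)CCC(=O)O[C@H]3[C@]2(C)CO[Si](C)(C)C(C)(C)C | intermediate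
22 | C6 tosylhydrazone of 21 (1S,4S,5S,aS,bR; C=N geometry not defined) | Cc1ccc(cc1)S(=O)(=O)NN=C1[C@H]2C=C(C)[C@H]3[C@]1(C)CCC(=O)O[C@H]3[C@]2(C)CO[Si](C)(C)C(C)(C)C | intermediate
23 | C6 N'-tosylhydrazino derivative from hydride addition to 22 (C6 configuration not defined, other centres as in 22) | Cc1ccc(cc1)S(=O)(=O)NNC1[C@H]2C=C(C)[C@H]3[C@]1(C)CCC(=O)O[C@H]3[C@]2(C)CO[Si](C)(C)C(C)(C)C | intermediate
24 | lactone silyl ether, as 21 but C6 is CH2 (1S,4R,5R,aS,bR) | C1[C@H]2C=C(C)[C@H]3[C@]1(C)CCC(=O)O[C@H]3[C@]2(C)CO[Si](C)(C)C(C)(C)C | intermediate
25 | lactone alcohol, as 24 but Ca bears CH2OH (1S,4R,5R,aS,bR) | C1[C@H]2C=C(C)[C@H]3[C@]1(C)CCC(=O)O[C@H]3[C@]2(C)CO | intermediate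
26 | lactone mesylate, as 24 but Ca bears CH2OMs (1S,4R,5R,aS,bR) | C1[C@H]2C=C(C)[C@H]3[C@]1(C)CCC(=O)O[C@H]3[C@]2(C)COS(C)(=O)=O | intermediate
27 | ring-opened hydroxy mesylate: bicyclo[2.2.2]oct-2-ene with C5 bearing CH3 and CH2CH2CO2CH3, Cb bearing OH, Ca bearing CH3 and CH2OMs (1S,4R,5R,aS,bR) | C1[C@H]2C=C(C)[C@@H]([C@]1(C)CCC(=O)OC)[C@@H](O)[C@]2(C)COS(C)(=O)=O | intermediate
28 | methyl 3-[(1R,2R,5S)-2-formyl-1,3-dimethyl-5-(prop-1-en-2-yl)cyclohex-3-en-1-yl]propanoate | C1[C@H](C(C)=C)C=C(C)[C@H](C=O)[C@]1(C)CCC(=O)OC | intermediate
29 | methyl 3-[(1R,2R,5S)-2-(hydroxymethyl)-1,3-dimethyl-5-(prop-1-en-2-yl)cyclohex-3-en-1-yl]propanoate | C1[C@H](C(C)=C)C=C(C)[C@H](CO)[C@]1(C)CCC(=O)OC | intermediate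
30 | umbelliferone (7-hydroxy-2H-chromen-2-one) | O=c1ccc2ccc(O)cc2o1 | starting material
31 | methyl 3-[(1R,2R,5S)-1,3-dimethyl-2-{[(2-oxo-2H-chromen-7-yl)oxy]methyl}-5-(prop-1-en-2-yl)cyclohex-3-en-1-yl]propanoate | C1[C@H](C(C)=C)C=C(C)[C@H](COc2ccc3ccc(=O)oc3c2)[C@]1(C)CCC(=O)OC | intermediate
32 | 3-[(1R,2R,5S)-1,3-dimethyl-2-{[(2-oxo-2H-chromen-7-yl)oxy]methyl}-5-(prop-1-en-2-yl)cyclohex-3-en-1-yl]propanoic acid | C=C(C)[C@@H]1C=C(C)[C@H](COc2ccc3ccc(=O)oc3c2)[C@](C)(CCC(=O)O)C1 | target

## Step count and least certain steps

Total: 18 steps. Longest linear sequence: 15 steps (steps 1–5 and 9–18); the alkenyl partner takes 3 steps (6–8).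

**Step 11 (key step, the one step beyond known chemistry).** The cycloaddition may fail to reach its transition state. The ester must take the disfavoured s-cis conformation to close a seven-membered ring, and the tether forces a regiochemistry opposite to the intrinsic polarity preference. Bimolecular dimerisation or slow decomposition of the dienone could then take over.

The fallback keeps the tethering logic but uses an all-carbon tether, which is covered by known intramolecular cycloadditions of such dienones, and inserts the lactone oxygen afterwards. It sets out from alcohol 8 and iodide 14 and comes back at 24.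
- Alcohol 8 is oxidised with Dess–Martin periodinane and aldehyde 9 is isolated.
- Alkenyllithium 15 (from 14 and t-BuLi) is added at −78 °C to the aldehyde in preference to the hindered ketone, giving the allylic alcohol (2S)-2-[(E)-6-(tert-butyldimethylsilyloxy)-3-hydroxy-5-methylhex-4-en-1-yl]-2,4-dimethylcyclohex-3-en-1-one F1 as a carbinol mixture.
- TMSOTf/Et3N gives the bis(trimethylsilyl) derivative F2, and Pd(OAc)2 then gives the dienone trimethylsilyl ether F3.
- Heating in dilute toluene closes the bicyclo[2.2.2]octenone and a cyclohexane ring, giving the tricyclic ketone F4.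
- Tosylhydrazone formation with concurrent loss of the trimethylsilyl ether gives the hydroxy tosylhydrazone F5, and catecholborane then NaOAc·3H2O gives, through the hydrazine F6, the deoxygenated alcohol F7.
- Dess–Martin oxidation gives the cyclohexanone F8.
- Baeyer–Villiger oxidation with bis(trimethylsilyl) peroxide and a Lewis acid (conditions that spare alkenes) moves the more substituted carbon Cb to oxygen with retention and gives 24.

**Step 16.** The transient aldehyde 28 may epimerise at C4, or its alkene may slip into conjugation, if methoxide acts on it faster than hydride reduces it. Lactone opening could also lag behind.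

The fallback separates the three events so that the aldehyde never meets excess base. It sets out from 26 and comes back at 29 without new compounds. Acid-catalysed methanolysis (TsOH, MeOH) gives hydroxy mesylate 27, which is isolated. One equivalent of KN(SiMe3)2 in THF at −78 °C triggers the fragmentation to aldehyde 28, which is quenched cold with acetic acid. A separate NaBH4 reduction at low temperature then gives 29.

**Step 13.** Hydride delivery to the hindered C=N bond may be slow (as may the condensation in step 12). Decomposition of the alkyldiazene could also take a radical course, opening the way to homoallyl–cyclopropylcarbinyl rearrangement of the bicyclic skeleton.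

The fallback sets out from 21 and comes back at 24. NaBH4 in THF–EtOH at 0 °C reduces only the ketone to the C6 alcohol F9. Thiocarbonyldiimidazole gives the imidazolyl thiocarbonate F10. Barton–McCombie deoxygenation with Bu3SnH at high concentration and AIBN, so that hydrogen transfer outpaces rearrangement, gives 24.

**Step 3.** The extended dienolate may be allylated partly at the γ-carbon, the facial selectivity may be lower than for saturated ketone enolates, and regiocontrol in forming 5 may be incomplete.

The fallback sets out from 4 and comes back at 6. Deconjugative α-allylation of the potassium dienolate (KOt-Bu, allyl bromide, t-BuOH–THF) gives racemic 2-allyl-2,4-dimethylcyclohex-3-en-1-one F11. Preparative chromatography on a chiral stationary phase separates it into 6 and its (R)-enantiomer F12, which is discarded.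

**Step 9.** Transmetalation of the β,β-disubstituted alkenyl trifluoroborate may be slow, so that protodeboronation or oxidative homocoupling consumes it.

The fallback sets out from 10 and comes back at 18.
- Oxalyl chloride with catalytic DMF gives the acid chloride F13.
- Commercial 2-methylpropane-1,3-diol is monosilylated to 3-[(tert-butyldimethylsilyl)oxy]-2-methylpropan-1-ol F14 and oxidised with Dess–Martin periodinane to the aldehyde F15.
- KN(SiMe3)2 at −78 °C gives the potassium enolate F16, which is O-acylated by F13 before β-elimination can intervene. This gives 18 together with its Z isomer F17.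
- The two are separated on AgNO3-impregnated silica and 18 continues.

## Further compounds

F1 | step 11 | (2S)-2-[(E)-6-(tert-butyldimethylsilyloxy)-3-hydroxy-5-methylhex-4-en-1-yl]-2,4-dimethylcyclohex-3-en-1-one (carbinol mixture) | O=C1CCC(C)=C[C@]1(C)CCC(O)/C=C(C)/CO[Si](C)(C)C(C)(C)C
F2 | step 11 | bis(trimethylsilyl) derivative of F1 (silyl enol ether and silyl ether) | C[Si](C)(C)OC1=CCC(C)=C[C@]1(C)CCC(O[Si](C)(C)C)/C=C(C)/CO[Si](C)(C)C(C)(C)C
F3 | step 11 | (6S)-6-[(E)-6-(tert-butyldimethylsilyloxy)-5-methyl-3-(trimethylsilyloxy)hex-4-en-1-yl]-4,6-dimethylcyclohexa-2,4-dien-1-one | O=C1C=CC(C)=C[C@]1(C)CCC(O[Si](C)(C)C)/C=C(C)/CO[Si](C)(C)C(C)(C)C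
F4 | step 11 | tricyclic ketone: bicyclo[2.2.2]octenone as in 21 with the carbocyclic bridge C5–CH2–CH2–CH(OSiMe3)–Cb | O=C1[C@H]2C=C(C)[C@H]3[C@]1(C)CCC(O[Si](C)(C)C)[C@H]3[C@]2(C)CO[Si](C)(C)C(C)(C)C
F5 | step 11 | C6 tosylhydrazone of desilylated F4 | Cc1ccc(cc1)S(=O)(=O)NN=C1[C@H]2C=C(C)[C@H]3[C@]1(C)CCC(O)[C@H]3[C@]2(C)CO[Si](C)(C)C(C)(C)C
F6 | step 11 | C6 N'-tosylhydrazino derivative from F5 | Cc1ccc(cc1)S(=O)(=O)NNC1[C@H]2C=C(C)[C@H]3[C@]1(C)CCC(O)[C@H]3[C@]2(C)CO[Si](C)(C)C(C)(C)C
F7 | step 11 | deoxygenated tricyclic alcohol (C6 is CH2) | C1[C@H]2C=C(C)[C@H]3[C@]1(C)CCC(O)[C@H]3[C@]2(C)CO[Si](C)(C)C(C)(C)C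
F8 | step 11 | tricyclic cyclohexanone with C=O next to Cb | C1[C@H]2C=C(C)[C@H]3[C@]1(C)CCC(=O)[C@H]3[C@]2(C)CO[Si](C)(C)C(C)(C)C
F0 | step 16 | none | none
F9 | step 13 | C6 alcohol from reduction of 21 (C6 configuration not defined) | OC1[C@H]2C=C(C)[C@H]3[C@]1(C)CCC(=O)O[C@H]3[C@]2(C)CO[Si](C)(C)C(C)(C)C
F10 | step 13 | O-(C6) 1H-imidazole-1-carbothioate of F9 | S=C(OC1[C@H]2C=C(C)[C@H]3[C@]1(C)CCC(=O)O[C@H]3[C@]2(C)CO[Si](C)(C)C(C)(C)C)n1ccnc1
F11 | step 3 | racemic 2-allyl-2,4-dimethylcyclohex-3-en-1-one | O=C1CCC(C)=CC1(C)CC=C
F12 | step 3 | (2R)-2-allyl-2,4-dimethylcyclohex-3-en-1-one | O=C1CCC(C)=C[C@@]1(C)CC=C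
F13 | step 9 | 3-[(1S)-1,3-dimethyl-6-oxocyclohex-2-en-1-yl]propanoyl chloride | O=C1CCC(C)=C[C@]1(C)CCC(Cl)=O
F14 | step 9 | 3-[(tert-butyldimethylsilyl)oxy]-2-methylpropan-1-ol (racemic) | CC(CO)CO[Si](C)(C)C(C)(C)C
F15 | step 9 | 3-[(tert-butyldimethylsilyl)oxy]-2-methylpropanal (racemic) | CC(C=O)CO[Si](C)(C)C(C)(C)C
F16 | step 9 | potassium 3-[(tert-butyldimethylsilyl)oxy]-2-methylprop-1-en-1-olate (E/Z mixture) | [K+].[O-]C=C(C)CO[Si](C)(C)C(C)(C)C
F17 | step 9 | (Z)-3-[(tert-butyldimethylsilyl)oxy]-2-methylprop-1-en-1-yl 3-[(1S)-1,3-dimethyl-6-oxocyclohex-2-en-1-yl]propanoate | O=C1CCC(C)=C[C@]1(C)CCC(=O)O/C=C(/C)CO[Si](C)(C)C(C)(C)C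
A1 | alternative 1 | cis-fused bicyclic lactone acetal with C1 trimethylsilyl enol ether (Diels–Alder adduct) | C1C(O[Si](C)(C)C)=C[C@H](C)[C@@H]2C(=O)O[C@@H](O[C@@H]3C[C@H](C)CC[C@H]3C(C)C)[C@]12C
A2 | alternative 1 | (5R)-5-menthyloxy-4-methylfuran-2(5H)-one | O=C1C=C(C)[C@H](O[C@@H]2C[C@H](C)CC[C@H]2C(C)C)O1
A3 | alternative 1 | (E)-2-(trimethylsilyloxy)penta-1,3-diene | C=C(O[Si](C)(C)C)/C=C/C
A4 | alternative 2 | cyclopropane-fused cis-bicyclic lactone retaining the C2=C3 alkene | C1C=C(C)[C@@H]2COC(=O)[C@H]3[C@]2(C)[C@@H]13
A5 | alternative 2 | (2,6-dimethylcyclohexa-2,5-dien-1-yl)methyl diazoacetate | [N-]=[N+]=CC(=O)OCC1C(C)=CCC=C1C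
A6 | alternative 2 | Rh2(5S-MEPY)4, dirhodium tetrakis[methyl (5S)-2-oxopyrrolidine-5-carboxylate] (hand to be matched to the substrate) | [Rh+2].[Rh+2].COC(=O)[C@@H]1CCC(=O)[N-]1.COC(=O)[C@@H]1CCC(=O)[N-]1.COC(=O)[C@@H]1CCC(=O)[N-]1.COC(=O)[C@@H]1CCC(=O)[N-]1
A7 | alternative 3 | 2-(hydroxymethyl)-3-methyl-3-[3-(tert-butyldimethylsilyloxy)propyl]-5-(prop-1-en-2-yl)cyclohexanone | C=C(C)[C@@H]1CC(=O)[C@H](CO)[C@](C)(CCCO[Si](C)(C)C(C)(C)C)C1
A8 | alternative 3 | (5S)-3-[3-(tert-butyldimethylsilyloxy)propyl]-5-(prop-1-en-2-yl)cyclohex-2-en-1-one | C=C(C)[C@@H]1CC(=O)C=C(CCCO[Si](C)(C)C(C)(C)C)C1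
A9 | alternative 3 | Me2CuLi (lithium dimethylcuprate) | [Li+].C[Cu-]C
A10 | alternative 3 | formaldehyde | C=O
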